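**Retrosynthetic overview**

1. End game: target 31 ⇐ 8α-alcohol 27 (Mitsunobu inversion with methacrylic acid, then the C11 acetate). The cyclopentenone of 27 ⇐ the C3 benzyl ether of hydroazulenone 17 (hydrogenolysis, oxidation, C4–C5 dehydrogenation). C14 and the C8 oxygen ⇐ the C8=C9–C10=O enone of 17 (conjugate borylation–oxidation, methylenation, hydroxyl-directed hydrogenation).
2. Key disconnection: bonds C2–C3 and C1–C5 of 17 ⇐ Prins–pinacol ring-enlarging cyclopentane annulation of the 1-vinylcyclohex-2-enyl silyl ether 16, which carries the C4–C3 dibenzyl acetal on C5.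
3. Feature: the arc C5–C6–C7–C8–C9–C10 of the seven-membered ring B, with C11–C13 on C7, is the six-membered ring of (−)-β-pinene with C7 already (S). Only C1 has to be inserted between C10 and C5, and that insertion is coupled to closure of the five-membered ring A (C1–C5).
4. 16 ⇐ (S)-enone 7 (nopinone, cyclobutane cleavage, Saegusa–Ito oxidation) by α'-Michael addition to nitropropene with Nef hydrolysis (C4, C15, C3), acetalisation and vinyl addition (C1, C2).
5. Ring order: the carbocycle C5–C10 comes from the chiral pool; rings A and B are formed together in step 9; no ring is formed afterwards.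

Key step: step 9

Remark: guaiane numbering is used for all compounds (C1/C5 ring fusion, C3 ketone, C4 bearing C15, C7 bearing C11–C13, C8 ester, C10 bearing C14). β is the face of the six- or seven-membered ring on which C7 carries C11. The target is (1R,7S,8R,10S), that is 1β-H, 8β-ester, 10β-methyl.
Remark: C3, C4 and C5 become sp2 centres in steps 15 and 16, so their configurations matter only for the course of step 9; the C4 configuration drawn is the one expected from step 5.
Remark: benzyloxytrimethylsilane 12, the commercial trimethylsilyl ether of benzyl alcohol, is used as the source of the benzyloxy groups.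

**Route**

Step 1
Reactants: 1 (−)-β-pinene
Product: 3 (+)-nopinone, via ozonide 2 (not isolated)
Conditions: O3, CH2Cl2, −78 °C; then Me2S, −78 °C → rt
Reagents that add atoms: ozone [O-][O+]=O
Why: Ozonolysis with reductive work-up cleaves only the exocyclic C=CH2 bond and leaves both bridgehead stereocentres untouched.

Step 2
Reactants: 3 (+)-nopinone
Product: 4 (S)-4-(2-acetoxypropan-2-yl)cyclohex-1-en-1-yl acetate
Conditions: Ac2O, BF3·OEt2, Zn(OAc)2, 0 °C → rt
Reagents that add atoms: acetic anhydride CC(=O)OC(C)=O
Why: Lewis-acid-promoted cyclobutane fragmentation (acetolysis) breaks the bridgehead–CMe2 bond next to the activated carbonyl group, acetate captures the tertiary cation and the enol is O-acetylated, so the double bond marks the former bridgehead side and the remaining stereocentre (later C7) is not touched.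

Step 3
Reactants: 4 enol acetate diacetate
Product: 6 bis(tert-butyldimethylsilyl) enol ether, via dilithium enolate alkoxide 5 (not isolated)
Conditions: MeLi (4.4 equiv), Et2O, 0 °C; then TBSOTf (4.5 equiv), −78 → 0 °C
Reagents that add atoms: tert-butyldimethylsilyl trifluoromethanesulfonate CC(C)(C)[Si](C)(C)OS(=O)(=O)C(F)(F)F; methyllithium [Li]C (lithium of intermediate 5 only)
Why: Cleavage of the enol acetate and of the tertiary acetate by methyllithium gives the lithium enolate without proton exchange, and O-silylation with the silyl triflate fixes the double bond on the same side, which is the only feature that keeps the two ring branches, and thus the configuration at C7, distinct.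

Step 4
Reactants: 6 bis-silyl enol ether
Product: 7 (S)-4-[2-(tert-butyldimethylsilyloxy)propan-2-yl]cyclohex-2-en-1-one
Conditions: Pd(OAc)2 (1.1 equiv), MeCN, rt → 40 °C
Reagents that add atoms: none
Why: Saegusa–Ito oxidation: the palladium enolate formed at C9 undergoes β-hydride elimination towards C8, which places the enone alkene regiospecifically next to the C7 stereocentre.

Step 5
Reactants: 7 (S)-enone, 8 (E)-1-nitroprop-1-ene
Product: 11 keto aldehyde (R)-2-[(1R,5S)-2-oxo-5-(2-silyloxypropan-2-yl)cyclohex-3-en-1-yl]propanal, via lithium dienolate 9 (not isolated), via lithium nitronate 10 (not isolated)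
Conditions: LiN(iPr)2 (LDA), THF, −78 °C; 8, −78 °C (no HMPA); then transfer into cold 3 M aq. H2SO4, −10 → 0 °C
Reagents that add atoms: water O (aldehyde oxygen); lithium diisopropylamide [Li+].CC(C)[N-]C(C)C (lithium of intermediates 9 and 10 only)
Why: Kinetic α'-deprotonation gives the cross-conjugated dienolate, its Michael addition to the nitroalkene should occur axially at C5 on the face opposite the C7 substituent (C5 trans to C7) through a synclinal open transition state with the nitro group near the enolate oxygen (C4), and the nitronate is hydrolysed at once by a Nef reaction in cold acid before it can add to C8 of the enone.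

Step 6
Reactants: 11 keto aldehyde, 12 benzyloxytrimethylsilane
Product: 13 (4S,6R)-6-[(R)-1,1-bis(benzyloxy)propan-2-yl]-4-[2-(tert-butyldimethylsilyloxy)propan-2-yl]cyclohex-2-en-1-one
Conditions: 12 (2.2 equiv), TMSOTf (5 mol %), CH2Cl2, −78 °C; pyridine quench
Reagents that add atoms: none
Why: Noyori acetalisation with an alkoxysilane and catalytic silyl triflate at −78 °C is selective for the aldehyde over the conjugated ketone and is not basic, so C4 and C5 are not epimerised.

Step 7
Reactants: 13 acetal enone, 14 vinylmagnesium bromide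
Product: 15 tertiary allylic alcohol (10α-OH, 10β-vinyl, 5α side chain, 7β substituent)
Conditions: 14, CeCl3, THF, −78 °C
Reagents that add atoms: none
Why: 1,2-Addition of the weakly basic organocerium reagent (no enolisation at C5) should occur anti to the pseudoaxial C5 side chain (Felkin–Anh), which places the vinyl group β and trans to the side chain and the hydroxyl group α.

Step 8
Reactants: 15 tertiary allylic alcohol
Product: 16 triethylsilyl ether of 15 (key-step precursor)
Conditions: KN(SiMe3)2, THF, −78 °C; TESCl, −78 → 0 °C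
Reagents that add atoms: chlorotriethylsilane CC[Si](CC)(CC)Cl
Why: Silylation of the tertiary potassium alkoxide with the silyl chloride avoids silyl triflate and acid, both of which would attack the acetal.

Step 9
Reactants: 16 1-vinylcyclohex-2-enyl triethylsilyl ether with dibenzyl acetal side chain
Product: 17 3α-benzyloxy-11-(tert-butyldimethylsilyloxy)-1βH,5βH-14-norguai-8-en-10-one (4β-methyl)
Conditions: SnCl4 (2 equiv), 2,6-di-tert-butyl-4-methylpyridine (0.3 equiv), CH2Cl2, −78 → −23 °C
Reagents that add atoms: none
Why: SnCl4 removes one benzyloxy group of the acetal and gives the (E)-oxocarbenium ion at C3; the terminal vinyl carbon C2 adds to it through a chair in which the vinyl group on C10 and the side chain on C5 are equatorial on the cyclohexene and the siloxy group is axial, and the charge that develops at C1 is taken up in the same event by the 1,2-shift of C5 from C10 to C1, while the siloxy oxygen becomes the C10 carbonyl group and the triethylsilyl group leaves with the benzyloxide. The closest known reaction type is the Prins–pinacol ring-enlarging cyclopentane annulation of 1-alkenyl-2-(2,2-dialkoxyethyl)cycloalkanol silyl ethers, which converts cyclohexanol substrates into cis-fused hydroazulenones. Ring A is closed by 6-endo attack of the alkene on the oxocarbenium ion (bond C2–C3) followed by contraction of that six-membered ring through the shift of C5 (bond C1–C5), and ring B arises from the same shift as a one-carbon enlargement of the cyclohexene to the cycloheptenone. C1 is set by the suprafacial migration of C5 with retention, which puts H-1 cis to H-5 and therefore β, and C3 is set by the equatorial position of the benzyloxy group of the (E)-oxocarbenium ion in the chair, trans to the equatorial C4 methyl group. The step needs C5 and not C9 to migrate: with the oxygen axial the ring bond C10–C5 lies close to the axis of the empty orbital at C1 whereas C10–C9 is nearly orthogonal to it, and this is secured by the trans relation of vinyl group and side chain from step 7. It also needs the acetal to ionise before the doubly allylic silyl ether, which the low temperature and the higher Lewis basicity of the acetal should secure, and the ring alkene helps because in the reacting half-chair the pseudoaxial C7 substituent meets only H-5.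

Step 10
Reactants: 17 hydroazulenone
Product: 19 3α-benzyloxy-8α-hydroxy-11-(tert-butyldimethylsilyloxy)-1βH,5βH-14-norguaian-10-one, via β-boryl ketone 18 (not isolated)
Conditions: CuCl (5 mol %), NaOtBu (10 mol %), 4,5-bis(diphenylphosphino)-9,9-dimethylxanthene (5 mol %), B2pin2, MeOH (2 equiv), THF, rt; then NaBO3·4H2O, THF/H2O, rt
Reagents that add atoms: sodium perborate [Na+].[Na+].O[B-]1(O)OO[B-](O)(O)OO1 (oxygen at C8); bis(pinacolato)diboron CC1(C)OB(OC1(C)C)B1OC(C)(C)C(C)(C)O1 (boryl group of intermediate 18 only)
Why: Copper-catalysed conjugate borylation: the boryl copper species should add to C8 on the face opposite the neighbouring C7 substituent (8α), methanol protonates the enolate, and perborate oxidises the C–B bond with retention under conditions mild enough to leave C1 and the β-hydroxy ketone intact.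

Step 11
Reactants: 19 β-hydroxy ketone
Product: 20 3α-benzyloxy-11-(tert-butyldimethylsilyloxy)-1βH,5βH-guai-10(14)-en-8α-ol
Conditions: Zn, CH2Br2, TiCl4, THF/CH2Cl2, 0 °C → rt
Reagents that add atoms: dibromomethane BrCBr
Why: Takai–Lombardo methylenation is not basic, so the β-hydroxy ketone should undergo neither retro-aldol cleavage nor elimination, C1 is not epimerised, and the free hydroxyl group is tolerated.

Step 12
Reactants: 20 homoallylic alcohol
Product: 21 3α-benzyloxy-11-(tert-butyldimethylsilyloxy)-1βH,5βH,10αH-guaian-8α-ol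
Conditions: [Ir(cod)(PCy3)(py)]PF6 (5 mol %), H2 (1 atm), CH2Cl2, rt
Reagents that add atoms: none
Why: Hydroxyl-directed hydrogenation: the cationic iridium catalyst bound to the 8α-hydroxyl group should deliver hydrogen to the α face of the exocyclic alkene, so that C14 ends β (trans to the hydroxyl group, cis to H-1), against the intrinsic preference for attack from the convex β face.

Step 13
Reactants: 21 8α-alcohol
Product: 22 8α-triethylsilyl ether of 21
Conditions: TESOTf, 2,6-lutidine, CH2Cl2, −78 → 0 °C
Reagents that add atoms: triethylsilyl trifluoromethanesulfonate CC[Si](CC)(CC)OS(=O)(=O)C(F)(F)F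
Why: Silylation of the secondary alcohol with silyl triflate and a hindered base keeps the C8 oxygen out of the C3 oxidation that follows, because the two secondary alcohols could not otherwise be told apart.

Step 14
Reactants: 22 benzyl ether
Product: 23 8α-triethylsilyloxy-11-(tert-butyldimethylsilyloxy)-1βH,5βH,10αH-guaian-3α-ol
Conditions: H2 (1 atm), Pd/C (10 %), EtOAc, rt
Reagents that add atoms: none
Why: Hydrogenolysis of the benzyl ether over Pd/C in ethyl acetate leaves both silyl ethers in place, and no alkene remains to be reduced.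

Step 15
Reactants: 23 C3 alcohol
Product: 24 8α-triethylsilyloxy-11-(tert-butyldimethylsilyloxy)-1βH,5βH,10αH-guaian-3-one
Conditions: Dess–Martin periodinane, NaHCO3, CH2Cl2, rt
Reagents that add atoms: none
Why: Dess–Martin oxidation of the only free alcohol under buffered conditions that do not touch the silyl ethers.

Step 16
Reactants: 24 C3 ketone
Product: 26 8α-triethylsilyloxy-11-(tert-butyldimethylsilyloxy)-1βH,10αH-guai-4-en-3-one, via trimethylsilyl enol ether 25 (not isolated)
Conditions: TMSCl, NaI, Et3N, MeCN, rt; pentane extraction; then Pd(OAc)2 (1.1 equiv), MeCN, rt → 40 °C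
Reagents that add atoms: chlorotrimethylsilane C[Si](C)(C)Cl (silyl group of intermediate 25 only)
Why: Thermodynamic silyl enol ether formation with iodotrimethylsilane made in situ gives the more substituted C3=C4 enol ether, and Saegusa–Ito oxidation then removes H-5 by β-hydride elimination to the tetrasubstituted C4=C5 enone (an exocyclic isomer, if formed, should isomerise to it), which erases C4 and C5 and leaves C1 untouched.

Step 17
Reactants: 26 bis-silyl enone
Product: 27 8α-hydroxy-11-(tert-butyldimethylsilyloxy)-1βH,10αH-guai-4-en-3-one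
Conditions: pyridinium p-toluenesulfonate (cat.), MeOH/CH2Cl2, 0 °C → rt
Reagents that add atoms: none
Why: Acid-catalysed methanolysis (desilylation) removes the secondary triethylsilyl ether much faster than the hindered tertiary tert-butyldimethylsilyl ether.

Step 18
Reactants: 27 8α-alcohol, 28 methacrylic acid
Product: 29 8β-methacryloyloxy-11-(tert-butyldimethylsilyloxy)-1βH,10αH-guai-4-en-3-one
Conditions: 28, PPh3, DIAD, toluene, 0 °C → rt
Reagents that add atoms: none
Why: Mitsunobu esterification: the carboxylate displaces the oxyphosphonium group at C8 with inversion (8α-OH to 8β-ester), as in the inversion of menthol-type alcohols, while the silylated C11 oxygen cannot interfere.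

Step 19
Reactants: 29 silyl ether
Product: 30 11-hydroxy-8β-methacryloyloxy-1βH,10αH-guai-4-en-3-one
Conditions: HF·pyridine, THF, 0 °C → rt
Reagents that add atoms: none
Why: Fluoride-mediated desilylation under acidic conditions cleaves the tertiary silyl ether without acyl migration and without attack on the methacrylate.

Step 20
Reactants: 30 tertiary alcohol
Product: 31 target, 11-acetoxy-8β-methacryloyloxy-1βH,10αH-guai-4-en-3-one
Conditions: Ac2O, DMAP, Et3N, CH2Cl2, rt → 40 °C
Reagents that add atoms: acetic anhydride CC(=O)OC(C)=O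
Why: DMAP-catalysed acetylation of the tertiary alcohol, the only nucleophilic group left.

**Compound list**

1 | (−)-β-pinene, (1S,5S)-6,6-dimethyl-2-methylenebicyclo[3.1.1]heptane | C=C1CC[C@H]2C[C@@H]1C2(C)C | starting material
2 | ozonide (spiro-1,2,4-trioxolane) of 1, not isolated | C1OOC2(O1)CC[C@H]1C[C@@H]2C1(C)C | intermediate
3 | (+)-nopinone, (1R,5S)-6,6-dimethylbicyclo[3.1.1]heptan-2-one | O=C1CC[C@H]2C[C@@H]1C2(C)C | intermediate
4 | (S)-4-(2-acetoxypropan-2-yl)cyclohex-1-en-1-yl acetate | CC(=O)OC1=CC[C@@H](C(C)(C)OC(C)=O)CC1 | intermediate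
5 | dilithium enolate alkoxide from 4, not isolated | [Li+].[Li+].[O-]C1=CC[C@@H](C(C)(C)[O-])CC1 | intermediate
6 | (S)-1-(tert-butyldimethylsilyloxy)-4-[2-(tert-butyldimethylsilyloxy)propan-2-yl]cyclohex-1-ene | CC(C)(C)[Si](C)(C)OC1=CC[C@@H](C(C)(C)O[Si](C)(C)C(C)(C)C)CC1 | intermediate
7 | (S)-4-[2-(tert-butyldimethylsilyloxy)propan-2-yl]cyclohex-2-en-1-one | O=C1C=C[C@@H](C(C)(C)O[Si](C)(C)C(C)(C)C)CC1 | intermediate
8 | (E)-1-nitroprop-1-ene | C/C=C/[N+](=O)[O-] | starting material
9 | lithium cross-conjugated dienolate of 7 (C5=C10–O, C8=C9), not isolated | [Li+].[O-]C1=CC[C@H](C(C)(C)O[Si](C)(C)C(C)(C)C)C=C1 | intermediate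
10 | lithium nitronate of the Michael adduct (C5 side chain trans to the C7 substituent), not isolated | O=C1C=C[C@@H](C(C)(C)O[Si](C)(C)C(C)(C)C)C[C@@H]1[C@@H](C)C=[N+]([O-])[O-].[Li+] | intermediate
11 | (R)-2-[(1R,5S)-5-[2-(tert-butyldimethylsilyloxy)propan-2-yl]-2-oxocyclohex-3-en-1-yl]propanal | O=C1C=C[C@@H](C(C)(C)O[Si](C)(C)C(C)(C)C)C[C@@H]1[C@@H](C)C=O | intermediate
12 | benzyloxytrimethylsilane | C[Si](C)(C)OCc1ccccc1 | starting material
13 | (4S,6R)-6-[(R)-1,1-bis(benzyloxy)propan-2-yl]-4-[2-(tert-butyldimethylsilyloxy)propan-2-yl]cyclohex-2-en-1-one | O=C1C=C[C@@H](C(C)(C)O[Si](C)(C)C(C)(C)C)C[C@@H]1[C@@H](C)C(OCc1ccccc1)OCc1ccccc1 | intermediate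
14 | vinylmagnesium bromide | C=C[Mg]Br | starting material
15 | 6-[1,1-bis(benzyloxy)propan-2-yl]-4-[2-(tert-butyldimethylsilyloxy)propan-2-yl]-1-vinylcyclohex-2-en-1-ol, OH cis to the C6 side chain and both trans to the C4 substituent (10α-OH, 10β-vinyl, 5α side chain, 7β substituent) | C1=C[C@](O)(C=C)[C@@H]([C@@H](C)C(OCc2ccccc2)OCc2ccccc2)C[C@@H]1C(C)(C)O[Si](C)(C)C(C)(C)C | intermediate
16 | triethylsilyl ether of 15 (key-step precursor) | C1=C[C@](O[Si](CC)(CC)CC)(C=C)[C@@H]([C@@H](C)C(OCc2ccccc2)OCc2ccccc2)C[C@@H]1C(C)(C)O[Si](C)(C)C(C)(C)C | intermediate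
17 | 3α-benzyloxy-11-(tert-butyldimethylsilyloxy)-4β-methyl-1βH,5βH-14-norguai-8-en-10-one (cis-fused) | C1=CC(=O)[C@H]2C[C@@H](OCc3ccccc3)[C@H](C)[C@H]2C[C@@H]1C(C)(C)O[Si](C)(C)C(C)(C)C | intermediate
18 | 8α-(pinacolatoboryl) ketone from 17, not isolated | CC1(C)OB(OC1(C)C)[C@H]1CC(=O)[C@H]2C[C@@H](OCc3ccccc3)[C@H](C)[C@H]2C[C@@H]1C(C)(C)O[Si](C)(C)C(C)(C)C | intermediate
19 | 3α-benzyloxy-8α-hydroxy-11-(tert-butyldimethylsilyloxy)-1βH,5βH-14-norguaian-10-one | O[C@H]1CC(=O)[C@H]2C[C@@H](OCc3ccccc3)[C@H](C)[C@H]2C[C@@H]1C(C)(C)O[Si](C)(C)C(C)(C)C | intermediate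
20 | 3α-benzyloxy-11-(tert-butyldimethylsilyloxy)-1βH,5βH-guai-10(14)-en-8α-ol | O[C@H]1CC(=C)[C@H]2C[C@@H](OCc3ccccc3)[C@H](C)[C@H]2C[C@@H]1C(C)(C)O[Si](C)(C)C(C)(C)C | intermediate
21 | 3α-benzyloxy-11-(tert-butyldimethylsilyloxy)-1βH,5βH,10αH-guaian-8α-ol | O[C@H]1C[C@H](C)[C@H]2C[C@@H](OCc3ccccc3)[C@H](C)[C@H]2C[C@@H]1C(C)(C)O[Si](C)(C)C(C)(C)C | intermediate
22 | 8α-triethylsilyl ether of 21 | CC[Si](CC)(CC)O[C@H]1C[C@H](C)[C@H]2C[C@@H](OCc3ccccc3)[C@H](C)[C@H]2C[C@@H]1C(C)(C)O[Si](C)(C)C(C)(C)C | intermediate
23 | 8α-triethylsilyloxy-11-(tert-butyldimethylsilyloxy)-1βH,5βH,10αH-guaian-3α-ol | CC[Si](CC)(CC)O[C@H]1C[C@H](C)[C@H]2C[C@@H](O)[C@H](C)[C@H]2C[C@@H]1C(C)(C)O[Si](C)(C)C(C)(C)C | intermediate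
24 | 8α-triethylsilyloxy-11-(tert-butyldimethylsilyloxy)-1βH,5βH,10αH-guaian-3-one | CC[Si](CC)(CC)O[C@H]1C[C@H](C)[C@H]2CC(=O)[C@H](C)[C@H]2C[C@@H]1C(C)(C)O[Si](C)(C)C(C)(C)C | intermediate
25 | 3-trimethylsilyloxy-guai-3-ene derivative of 24 (C3=C4 enol ether), not isolated | CC[Si](CC)(CC)O[C@H]1C[C@H](C)[C@H]2CC(O[Si](C)(C)C)=C(C)[C@H]2C[C@@H]1C(C)(C)O[Si](C)(C)C(C)(C)C | intermediate
26 | 8α-triethylsilyloxy-11-(tert-butyldimethylsilyloxy)-1βH,10αH-guai-4-en-3-one | CC[Si](CC)(CC)O[C@H]1C[C@H](C)[C@H]2CC(=O)C(C)=C2C[C@@H]1C(C)(C)O[Si](C)(C)C(C)(C)C | intermediate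
27 | 8α-hydroxy-11-(tert-butyldimethylsilyloxy)-1βH,10αH-guai-4-en-3-one | O[C@H]1C[C@H](C)[C@H]2CC(=O)C(C)=C2C[C@@H]1C(C)(C)O[Si](C)(C)C(C)(C)C | intermediate
28 | methacrylic acid | C=C(C)C(=O)O | starting material
29 | 8β-methacryloyloxy-11-(tert-butyldimethylsilyloxy)-1βH,10αH-guai-4-en-3-one | C=C(C)C(=O)O[C@@H]1C[C@H](C)[C@H]2CC(=O)C(C)=C2C[C@@H]1C(C)(C)O[Si](C)(C)C(C)(C)C | intermediate
30 | 11-hydroxy-8β-methacryloyloxy-1βH,10αH-guai-4-en-3-one | C=C(C)C(=O)O[C@@H]1C[C@H](C)[C@H]2CC(=O)C(C)=C2C[C@@H]1C(C)(C)O | intermediate
31 | (1R,7S,8R,10S)-11-acetoxy-8-methacryloyloxy-guai-4-en-3-one (CNP0318307.1) | C=C(C)C(=O)O[C@@H]1C[C@H](C)[C@H]2CC(=O)C(C)=C2C[C@@H]1C(C)(C)OC(C)=O | target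

**Step count and risks**

Total step count: 20. Longest linear sequence: 20 steps from 1 (the route is fully linear).

Steps most likely to fail:

Step 9 (key step). The Lewis acid may ionise the doubly allylic C10–O bond instead of the acetal, with loss of the silanol. The six-membered ring may also close without the 1,2-shift, because the charge at C1 is only that of a secondary cation. The cyclisation may be slow because the reacting half-chair places the C7 substituent pseudoaxial. The fallback is a thionium-terminated variant that stabilises the charge at C1 and so speeds the cyclisation relative to silyl ether ionisation. It sets out from compound 13. Addition of 1-(phenylthio)vinyllithium (phenyl vinyl sulfide, t-BuLi, THF, −78 °C, then CeCl3) should give the tertiary alcohol F1, and silylation as in step 8 the triethylsilyl ether F2. SnCl4 under the conditions of step 9 should then give the 1-phenylthio hydroazulenone F3, in which sulfur stands where H-1 belongs. Reductive removal of sulfur with SmI2 in THF/MeOH at −78 °C, with protonation of the enolate at C1 on the convex face syn to H-5, comes back to the route at compound 17.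

Step 5. The nitronate may add a second time, intramolecularly, to C8 of the enone (bicyclo[2.2.2]octanone formation). The Nef hydrolysis of the primary nitronate may stop short of the aldehyde. Part of the enolate may be attacked on the face syn to the C7 substituent. The fallback introduces C4, C15 and C3 as a but-3-en-2-yl group and unmasks the aldehyde by oxidative cleavage, so that no nitronate is formed. It sets out from compound 7. LDA and then TMSCl should give the 2-silyloxy diene F4. Iridium-catalysed branch-selective allylic alkylation ([Ir(cod)Cl]2, a BINOL-derived phosphoramidite, CsF, ZnF2, (E)-but-2-enyl methyl carbonate, DME) should give the α'-(but-3-en-2-yl) enone F5, again by attack anti to the C7 substituent. Dihydroxylation of the terminal alkene in preference to the electron-poor enone alkene with glycol cleavage in the same flask (OsO4 cat., NaIO4, 2,6-lutidine, dioxane/H2O) comes back to the route at compound 11.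

Step 18. Substitution at C8 has to pass the C7 substituent, so elimination to an alkene or recovery of the alcohol may win over inversion. The fallback inverts C8 by oxidation and reduction. It sets out from compound 27. Dess–Martin oxidation (buffered, no base, so that C7 is not epimerised) should give the 3,8-dione F6. NaBH4 in MeOH/CH2Cl2 at −78 °C should reduce the saturated C8 ketone in preference to the cyclopentenone, from the α face opposite the C7 substituent, to give the 8β-alcohol F7. Acylation with methacrylic anhydride, DMAP and Et3N in CH2Cl2 comes back to the route at compound 29.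

Further compounds
F1 | step 9 | 1-[1-(phenylthio)vinyl] analogue of alcohol 15 | C1=C[C@](O)(C(=C)Sc2ccccc2)[C@@H]([C@@H](C)C(OCc2ccccc2)OCc2ccccc2)C[C@@H]1C(C)(C)O[Si](C)(C)C(C)(C)C
F2 | step 9 | triethylsilyl ether of F1 | C1=C[C@](O[Si](CC)(CC)CC)(C(=C)Sc2ccccc2)[C@@H]([C@@H](C)C(OCc2ccccc2)OCc2ccccc2)C[C@@H]1C(C)(C)O[Si](C)(C)C(C)(C)C
F3 | step 9 | 1β-phenylthio analogue of hydroazulenone 17 | C1=CC(=O)[C@@]2(Sc3ccccc3)C[C@@H](OCc3ccccc3)[C@H](C)[C@H]2C[C@@H]1C(C)(C)O[Si](C)(C)C(C)(C)C
F4 | step 5 | (S)-2-trimethylsilyloxy-5-[2-(tert-butyldimethylsilyloxy)propan-2-yl]cyclohexa-1,3-diene | C[Si](C)(C)OC1=CC[C@H](C(C)(C)O[Si](C)(C)C(C)(C)C)C=C1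
F5 | step 5 | 6-(but-3-en-2-yl)-4-[2-(tert-butyldimethylsilyloxy)propan-2-yl]cyclohex-2-en-1-one, side chain trans to the C4 substituent | O=C1C=C[C@@H](C(C)(C)O[Si](C)(C)C(C)(C)C)C[C@@H]1[C@@H](C)C=C
F6 | step 18 | 11-(tert-butyldimethylsilyloxy)-1βH,10αH-guai-4-ene-3,8-dione | O=C1C[C@H](C)[C@H]2CC(=O)C(C)=C2C[C@@H]1C(C)(C)O[Si](C)(C)C(C)(C)C
F7 | step 18 | 8β-hydroxy-11-(tert-butyldimethylsilyloxy)-1βH,10αH-guai-4-en-3-one | O[C@@H]1C[C@H](C)[C@H]2CC(=O)C(C)=C2C[C@@H]1C(C)(C)O[Si](C)(C)C(C)(C)C
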